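Retrosynthesis: the C2 acetate is removed, then both oxiranes are opened, C3–O–C4 in the ten-membered ring and C13–O–C14 in the six-membered ring. Both are cis-disubstituted and each has an oxygen-bearing neighbour (C2, C12). They therefore come from a (Z)-C3=C4 allylic alcohol and from a C13=C14 cyclohexene whose β face carries the C1 methyl, the C11 methyl and the C12 acetoxy group.
Further cuts, in this order: lactone O7–C19, C6–C7 (chloroallylation), C8–C9 (aldol), C2–C3 (alkyne acylation), C1–C14 and C10–C11 (Diels–Alder).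
Forward order: the six-membered ring is made first. A temporary C9–O–C12 lactone bridge then places O12 and C13=C14. The chlorodienyl arm and the malate unit follow, then the ten-membered ring, the γ-lactone, and last both oxiranes in one flask.
Stereochemistry: C1, C10 and C11 come from an oxazolidinone auxiliary, C12 from the lactone tether, C2 from a reagent-controlled ketone reduction, and C8 and C17 from (S)-malate. C9 is set in the aldol step and C6/C7 in the ring closure. C3/C4 are set by a vanadate tether on O2 and C13/C14 by the blocked β face.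

Key step: step 31

Assumption: briarane numbering is used for all intermediates, and β is the face of the six-membered ring that bears the C1 methyl. The target structure has O2 and the C3–C4 oxirane oxygen on the same face of the ten-membered ring. Lactol carbons are anomeric mixtures and are written without configuration.

Step 1
Reactants: 1 tert-butyl 2-bromopropanoate
Product: 3 tert-butyl 2-(triphenyl-λ5-phosphanylidene)propanoate, via phosphonium bromide 2 (not isolated)
Conditions: PPh3, toluene, 90 °C; then aq. NaOH, CH2Cl2, rt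
Reagents that add atoms: triphenylphosphine, c1ccc(cc1)P(c1ccccc1)c1ccccc1
Why: SN2 quaternisation of PPh3 by the α-bromo ester followed by deprotonation is the standard preparation of a stabilised Wittig ylide, and the racemic centre of 1 is erased.

Step 2
Reactants: 3 tert-butyl 2-(triphenyl-λ5-phosphanylidene)propanoate; 4 glyoxylic acid monohydrate
Product: 5 (E)-4-tert-butoxy-3-methyl-4-oxobut-2-enoic acid
Conditions: CH2Cl2, 0 °C → rt; extraction into aq. NaHCO3, then acidification
Reagents that add atoms: none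
Why: Wittig olefination with a stabilised α-methyl ylide is E-selective, so the two carbonyl groups (future C2 and C9) end up trans, and base extraction frees the acid from Ph3PO.

Step 3
Reactants: 5 (E)-4-tert-butoxy-3-methyl-4-oxobut-2-enoic acid; 6 (S)-4-benzyl-1,3-oxazolidin-2-one
Product: 8 tert-butyl (E)-4-[(4S)-4-benzyl-2-oxo-1,3-oxazolidin-3-yl]-2-methyl-4-oxobut-2-enoate, via mixed pivalic anhydride 7 (not isolated)
Conditions: tBuCOCl, Et3N, THF, −20 °C; then 6, LiCl, −20 °C → rt
Reagents that add atoms: none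
Why: N-acylation of the oxazolidinone through a mixed pivalic anhydride takes place at the less hindered enoyl carbonyl and leaves the alkene geometry untouched.

Step 4
Reactants: 8 tert-butyl (E)-4-[(4S)-4-benzyl-2-oxo-1,3-oxazolidin-3-yl]-2-methyl-4-oxobut-2-enoate; 9 (E)-penta-1,3-diene
Product: 10 tert-butyl (1S,5S,6S)-6-{[(4S)-4-benzyl-2-oxo-1,3-oxazolidin-3-yl]carbonyl}-1,5-dimethylcyclohex-3-ene-1-carboxylate
Conditions: Et2AlCl (1.4 equiv), 9 (excess), CH2Cl2, −78 → −20 °C
Reagents that add atoms: none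
Why: In this auxiliary-controlled Diels–Alder reaction the aluminium chelate of the s-cis imide is attacked on the face away from the benzyl group (C1, C10), the imide carbonyl lies endo (C11 methyl cis to C9), the CH2 terminus of the diene bonds to the imide β-carbon C1 (ortho rule), and the E alkene puts C2 and C9 trans.

Step 5
Reactants: 10 Diels–Alder adduct
Product: 11 (1S,2S,6S)-6-(tert-butoxycarbonyl)-2,6-dimethylcyclohex-3-ene-1-carboxylic acid
Conditions: LiOH, H2O2, THF–H2O, 0 °C; then aq. Na2SO3; HCl to pH 3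
Reagents that add atoms: hydrogen peroxide, OO
Why: Hydroperoxide cleavage of an N-acyl oxazolidinone attacks the exocyclic carbonyl even in hindered imides, spares the tert-butyl ester and does not epimerise C10.

Step 6
Reactants: 11 cyclohexene acid
Product: 12 iodolactone tert-butyl (1S,2S,4R,5R,8R)-4-iodo-2,8-dimethyl-7-oxo-6-oxabicyclo[3.2.1]octane-2-carboxylate (lactone oxygen β at C12 and iodine α at C13)
Conditions: I2, NaHCO3, THF–H2O, 0 °C, dark
Reagents that add atoms: iodine, [I][I]
Why: In the iodolactonisation the β-oriented C9 carboxylate opens the α-iodonium ion at C12 by anti addition to give the γ-lactone, which fixes O12 cis to C9 (β) and places iodine α at C13.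

Step 7
Reactants: 12 iodolactone
Product: 13 tert-butyl (1S,2S,5S,8R)-2,8-dimethyl-7-oxo-6-oxabicyclo[3.2.1]oct-3-ene-2-carboxylate (C9–O–C12 lactone bridge on the β face and C13=C14)
Conditions: DBU, toluene, 80 °C
Reagents that add atoms: none
Why: E2 dehydroiodination can use only the antiperiplanar C14 hydrogen, because C12 is a bridgehead carbon, so the alkene forms at C13=C14.

Step 8
Reactants: 13 unsaturated lactone ester
Product: 14 (1S,2S,5S,8R)-2,8-dimethyl-7-oxo-6-oxabicyclo[3.2.1]oct-3-ene-2-carboxylic acid (free C2 acid)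
Conditions: CF3CO2H–CH2Cl2 (1:3), 0 °C → rt
Reagents that add atoms: none
Why: Acidolysis of the tert-butyl ester (alkyl–oxygen cleavage) frees the C2 acid without base or nucleophile, so the lactone stays closed.

Step 9
Reactants: 15 ethynyltrimethylsilane; 16 (tert-butyldimethylsilyloxy)acetaldehyde
Product: 18 1-(tert-butyldimethylsilyloxy)-4-(trimethylsilyl)but-3-yn-2-ol (racemic), via lithium acetylide 17 (not isolated)
Conditions: n-BuLi, THF, −78 °C; then 16, −78 °C; aq. NH4Cl
Reagents that add atoms: none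
Why: This is the 1,2-addition of a lithium acetylide to an aldehyde, and the carbinol centre is removed in the next step.

Step 10
Reactants: 18 propargylic alcohol
Product: 19 1-(tert-butyldimethylsilyloxy)-4-(trimethylsilyl)but-3-yn-2-one
Conditions: Dess–Martin periodinane, NaHCO3, CH2Cl2, 0 °C → rt
Reagents that add atoms: none
Why: Dess–Martin oxidation of a propargylic alcohol is neutral and mild enough for both silyl groups and for the ynone that forms.

Step 11
Reactants: 19 ynone; 20 (chloromethyl)triphenylphosphonium chloride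
Product: 22 (E)-tert-butyl{[2-(chloromethylidene)-4-(trimethylsilyl)but-3-yn-1-yl]oxy}dimethylsilane (Cl cis to the alkynyl group), via chloromethylene ylide 21 (not isolated)
Conditions: 20, NaN(SiMe3)2, THF, −78 °C; then 19, −78 °C → rt; geometric isomers separated on silica
Reagents that add atoms: none
Why: Wittig chloromethylenation of the ketone builds C5=C6 together with its chlorine; both geometric isomers are expected and separable, and the E isomer (Cl trans to CH2O) is carried on.

Step 12
Reactants: 22 silylated chloroenyne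
Product: 23 (E)-tert-butyl{[2-(chloromethylidene)but-3-yn-1-yl]oxy}dimethylsilane
Conditions: K2CO3 (cat.), MeOH, 0 °C
Reagents that add atoms: none
Why: Base-catalysed methanolysis (protiodesilylation) cleaves only the C(sp)–SiMe3 bond, since the silyl ether and the vinyl chloride are inert.

Step 13
Reactants: 14 lactone acid; 23 terminal chloroenyne
Product: 25 ynone in which the C2 ketone joins C1 of the lactone core (C1 C10 C11 C12 as in 13) to the arm C3≡C4–C5(=C6HCl)–C16H2OTBS (E), via acid chloride 24 (not isolated)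
Conditions: (COCl)2, DMF (cat.), CH2Cl2, 0 °C → rt, concentrate; then 23, CuI (10 mol %), Et3N, toluene, rt
Reagents that add atoms: none
Why: Acid chloride formation followed by copper-catalysed acylation of the terminal alkyne (a palladium-free acyl Sonogashira-type coupling) suits pivaloyl-like chlorides, which cannot form ketenes, and copper acetylides do not attack the lactone.

Step 14
Reactants: 25 ynone
Product: 26 (2S)-propargylic alcohol (C2 configuration of the target, other centres as in 25)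
Conditions: (S)-Me-CBS oxazaborolidine (0.5 equiv), catecholborane, CH2Cl2–toluene, −78 °C
Reagents that add atoms: none
Why: In the Corey–Bakshi–Shibata reduction the ketone binds with quaternary C1 as the large group and the rod-like alkynyl as the small group, so the (S)-catalyst sets C2 under reagent control.

Step 15
Reactants: 26 propargylic alcohol
Product: 27 C2 tert-butyldimethylsilyl ether of 26
Conditions: tBuMe2SiOTf, 2,6-lutidine, CH2Cl2, 0 °C
Reagents that add atoms: tert-butyldimethylsilyl triflate, CC(C)(C)[Si](C)(C)OS(=O)(=O)C(F)(F)F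
Why: Silylation with a silyl triflate copes with the neopentyl-type carbinol and masks O2 for the basic and acylating steps ahead.

Step 16
Reactants: 27 silylated enyne
Product: 28 (3Z,5E)-chlorodiene lactone with C3=C4 cis (stereocentres as in 27)
Conditions: H2 (1 atm), Pd/CaCO3 poisoned with Pb(OAc)2 (Lindlar type), quinoline, EtOAc, rt
Reagents that add atoms: none
Why: Lindlar semihydrogenation adds H2 syn to the alkyne and gives (Z)-C3=C4, while the vinyl chloride and the hindered C13=C14 alkene react more slowly.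

Step 17
Reactants: 28 chlorodiene lactone
Product: 29 bridged lactol (C9 hemiacetal to O12, both anomers)
Conditions: iBu2AlH (1.1 equiv), CH2Cl2, −78 °C; aq. potassium sodium tartrate
Reagents that add atoms: none
Why: Partial reduction of a lactone with one equivalent of iBu2AlH at low temperature stops at the aluminium lactolate, giving a masked C9 aldehyde that frees O12 when it opens.

Step 18
Reactants: 30 dimethyl (S)-malate
Product: 32 dimethyl (2S,3R)-2-hydroxy-3-methylbutanedioate, via dilithium alkoxide enolate 31 (not isolated)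
Conditions: LiN(iPr)2 (2.2 equiv), THF, −78 → −20 °C; then MeI, −78 °C; aq. NH4Cl
Reagents that add atoms: iodomethane, C[I]
Why: In the Fráter–Seebach alkylation the chelated alkoxide enolate is methylated anti to the carbinol oxygen, which gives the (2S,3R) diester and so sets C17.

Step 19
Reactants: 32 dimethyl (2S,3R)-2-hydroxy-3-methylbutanedioate
Product: 33 (2S,3R)-2-hydroxy-3-methylbutanedioic acid
Conditions: KOH, H2O–MeOH, rt; HCl to pH 1, continuous extraction
Reagents that add atoms: potassium hydroxide, [K+].[OH-]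
Why: Both methyl esters are saponified, and the carboxylate formed resists deprotonation at C17, so no epimerisation is expected.

Step 20
Reactants: 33 (2S,3R)-2-hydroxy-3-methylbutanedioic acid
Product: 34 (2R)-2-[(2S,4S)-2-tert-butyl-5-oxo-1,3-dioxolan-4-yl]propanoic acid (cis-dioxolanone)
Conditions: tBuCHO, TsOH (cat.), H2SO4 (cat.), pentane, reflux, Dean–Stark trap
Reagents that add atoms: pivalaldehyde, CC(C)(C)C=O
Why: Acid-catalysed acetalisation of the α-hydroxy acid unit gives the five-membered cis-dioxolanone under thermodynamic control (self-regeneration of stereocentres), storing the C8 configuration in the acetal carbon.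

Step 21
Reactants: 34 dioxolanone acid
Product: 35 tert-butyl (2R)-2-[(2S,4S)-2-tert-butyl-5-oxo-1,3-dioxolan-4-yl]propanoate
Conditions: tBuOC(=NH)CCl3, CH2Cl2–cyclohexane, rt
Reagents that add atoms: tert-butyl 2,2,2-trichloroacetimidate, CC(C)(C)OC(=N)C(Cl)(Cl)Cl
Why: Imidate esterification needs neither base nor strong acid, so the acetal and C17 are untouched, and the tert-butyl ester is chosen because it resists alkoxide attack and iBu2AlH at −78 °C.

Step 22
Reactants: 29 bridged lactol; 35 dioxolanone tert-butyl ester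
Product: 37 aldol adduct with new C8–C9 bond and free 9-OH and 12-OH (dioxolanone intact), via lithium enolate 36 (not isolated)
Conditions: 35 (2.0 equiv), LiN(SiMe3)2 (2.0 equiv), THF, −78 °C; then 29 pre-treated with LiN(SiMe3)2 (1.0 equiv), −78 → −40 °C; aq. NH4Cl
Reagents that add atoms: none
Why: In this aldol addition to the hydroxy aldehyde released from the lithium lactolate, the electrophile enters anti to the tert-butyl group (retention at C8), the Zimmerman–Traxler chair of the ring-locked enolate puts O9 anti to O8, and the Felkin–Anh preference of the aldehyde (C1 as large group) points the same way, so C8 and C9 form in a matched case.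

Step 23
Reactants: 37 aldol adduct
Product: 39 α-hydroxy aldehyde (C7 CHO with free 8-OH 9-OH 12-OH and C19 tert-butyl ester), via dioxolanyl lactol 38 (not isolated)
Conditions: iBu2AlH (4.5 equiv), CH2Cl2, −78 °C; aq. potassium sodium tartrate; then AcOH–H2O–THF, rt, evaporation of tBuCHO
Reagents that add atoms: none
Why: iBu2AlH reduces the activated acylal-type carbonyl to a lactol that sheds pivalaldehyde under mild acid, whereas hindered tert-butyl esters survive this reagent at −78 °C.

Step 24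
Reactants: 39 α-hydroxy aldehyde
Product: 40 9,12-diacetate of 39
Conditions: Ac2O, pyridine, DMAP (cat.), CH2Cl2, 0 °C → rt
Reagents that add atoms: acetic anhydride, CC(=O)OC(C)=O
Why: DMAP-catalysed acetylation esterifies the two secondary hydroxyls, while the tertiary 8-OH is inert and the aldehyde has no α-hydrogen.

Step 25
Reactants: 40 diacetate
Product: 41 primary allylic alcohol (C16 OH free, C2 silyl ether kept)
Conditions: HF·pyridine, pyridine, THF, 0 °C
Reagents that add atoms: none
Why: Buffered HF·pyridine cleaves the unhindered primary allylic silyl ether much faster than the neopentyl-type secondary one at C2.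

Step 26
Reactants: 41 allylic alcohol
Product: 43 allylic bromide (C16 Br), via allylic mesylate 42 (not isolated)
Conditions: MsCl, Et3N, CH2Cl2, −30 °C; then LiBr, THF, 0 °C
Reagents that add atoms: lithium bromide, [Li+].[Br-]
Why: Mesylation followed by SN2 displacement with bromide converts only the primary allylic alcohol, avoids phosphorus reagents that could attack the aldehyde, and keeps the C5=C6 geometry.

Step 27
Reactants: 43 allylic bromide
Product: 44 C8 triethylsilyl ether of 43
Conditions: Et3SiOTf, 2,6-lutidine, CH2Cl2, −78 → 0 °C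
Reagents that add atoms: triethylsilyl triflate, CC[Si](CC)(CC)OS(=O)(=O)C(F)(F)F
Why: Silylation of the tertiary hydroxyl with a silyl triflate removes the chelating group next to the aldehyde, so the ring closure runs under Felkin–Anh control.

Step 28
Reactants: 44 bromo aldehyde
Product: 46 ten-membered carbocycle with C6–C7 bond and anti 6-Cl/7-OH and exocyclic C5=C16, via chloroallylchromium species 45 (not isolated)
Conditions: CrCl2 (8 equiv, nickel-free), THF, slow addition of 44 to about 1 mM, rt; aq. sodium serinate work-up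
Reagents that add atoms: none
Why: Proposed new method: two equivalents of divalent chromium reduce the allylic bromide to γ-chloroallylchromium species 45, which equilibrates to the isomer with Cl trans to CH2Cr and adds through C6 to the C7 aldehyde in a six-membered chair, giving the anti Cl/OH pair and shifting the alkene to C5=C16; attack anti to the C8–OSiEt3 bond (Felkin–Anh, with C17 as the small group) sets C7. The closest known reactions are the intermolecular CrCl2-mediated addition of 1,3-dichloropropene to aldehydes (anti vinyl chlorohydrins) and Nozaki–Hiyama allylation macrocyclisations of ω-formyl allylic bromides to ten- to fourteen-membered carbocycles; combining the two in one ring closure is new.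

Step 29
Reactants: 46 hydroxy tert-butyl ester
Product: 47 γ-lactone (O7–C19) with free 8-OH and C2 silyl ether
Conditions: CF3CO2H–CH2Cl2 (1:9), 0 °C
Reagents that add atoms: none
Why: In this acid-induced lactonisation CF3CO2H cleaves the tert-butyl ester and the tertiary silyl ether and the 7-OH closes the five-membered lactone, and no base is present that could turn the chlorohydrin into an oxirane.

Step 30
Reactants: 47 silylated lactone
Product: 48 triene with free (2R)-hydroxyl, (Z)-C3=C4, C5=C16, C13=C14, 6-Cl, 9- and 12-acetates, 8-OH and the γ-lactone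
Conditions: HF·pyridine, THF, 0 °C → rt
Reagents that add atoms: none
Why: Desilylation with HF·pyridine frees O2 under conditions that the acetates, the lactone and the allylic chloride tolerate.

Step 31
Reactants: 48 triene
Product: 50 bis-oxirane (2-deacetyl target), via C3–C4 mono-oxirane 49 (not isolated)
Conditions: VO(acac)2 (5 mol %), tBuOOH (1.5 equiv, in decane), CH2Cl2, 0 °C; then NaHCO3, mCPBA (3 equiv), 0 °C → rt
Reagents that add atoms: tert-butyl hydroperoxide, CC(C)(C)OO; 3-chloroperbenzoic acid, OOC(=O)c1cccc(Cl)c1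
Why: The C2 hydroxyl exchanges onto pentavalent vanadium, which also binds tBuOO, and one oxygen atom passes in a concerted step to C3=C4 (vanadium-catalysed hydroxyl-directed epoxidation, giving 49); mCPBA added to the same flask then epoxidises C13=C14 by the concerted butterfly mechanism (Prilezhaev reaction). Each oxirane closes by suprafacial transfer of a single oxygen atom to both alkene carbons at once, so the Z alkene and the ring cis alkene become cis-disubstituted oxiranes and four C–O bonds form in one operation. C3 and C4 are set by the vanadate tether, which needs an O–C2–C3=C4 angle near 50°; in a medium-ring (Z)-allylic alcohol this turns C1 and the ring away from the attacked face and gives the oxirane cis to O2, as in the target and as known for cyclooct-2-enol and cyclonon-2-enol. A peracid needs about 120° and gives the trans epoxy alcohol in such rings, so vanadium acts first and the peracid is added only after C3=C4 is consumed. C13 and C14 are set by sterics, because the C1 methyl, the C11 methyl and the C12 acetoxy group all stand on the β face and the capped O12 cannot direct, so oxygen arrives from the α face. The step must oxidise two of three alkenes: vanadium touches only the allylic-alcohol alkene, and C5=C16, then flanked by the oxirane and the C6 chloride, is too electron-poor to compete with C13=C14.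

Step 32
Reactants: 50 bis-oxirane
Product: 51 CNP0229305.1 (target)
Conditions: Ac2O, pyridine, DMAP (cat.), CH2Cl2, rt
Reagents that add atoms: acetic anhydride, CC(=O)OC(C)=O
Why: DMAP-catalysed acetylation reaches the only secondary hydroxyl (C2); the tertiary 8-OH does not react, and the mild medium leaves both oxiranes and the chloride intact.

Compound list
1 | tert-butyl 2-bromopropanoate (racemic) | CC(Br)C(=O)OC(C)(C)C | starting material
2 | (1-tert-butoxy-1-oxopropan-2-yl)triphenylphosphonium bromide | CC(C(=O)OC(C)(C)C)[P+](c1ccccc1)(c1ccccc1)c1ccccc1.[Br-] | intermediate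
3 | tert-butyl 2-(triphenyl-λ5-phosphanylidene)propanoate | CC(C(=O)OC(C)(C)C)=P(c1ccccc1)(c1ccccc1)c1ccccc1 | intermediate
4 | glyoxylic acid monohydrate | OC(O)C(=O)O | starting material
5 | (E)-4-tert-butoxy-3-methyl-4-oxobut-2-enoic acid | CC(C)(C)OC(=O)/C(C)=C/C(=O)O | intermediate
6 | (S)-4-benzyl-1,3-oxazolidin-2-one | O=C1N[C@@H](Cc2ccccc2)CO1 | starting material
7 | mixed pivalic anhydride of 5 | CC(C)(C)OC(=O)/C(C)=C/C(=O)OC(=O)C(C)(C)C | intermediate
8 | tert-butyl (E)-4-[(4S)-4-benzyl-2-oxo-1,3-oxazolidin-3-yl]-2-methyl-4-oxobut-2-enoate | CC(C)(C)OC(=O)/C(C)=C/C(=O)N1[C@@H](Cc2ccccc2)COC1=O | intermediate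
9 | (E)-penta-1,3-diene | C=C/C=C/C | starting material
10 | tert-butyl (1S,5S,6S)-6-{[(4S)-4-benzyl-2-oxo-1,3-oxazolidin-3-yl]carbonyl}-1,5-dimethylcyclohex-3-ene-1-carboxylate | CC(C)(C)OC(=O)[C@]1(C)[C@H]([C@@H](C)C=CC1)C(=O)N1[C@@H](Cc2ccccc2)COC1=O | intermediate
11 | (1S,2S,6S)-6-(tert-butoxycarbonyl)-2,6-dimethylcyclohex-3-ene-1-carboxylic acid | CC(C)(C)OC(=O)[C@]1(C)[C@H]([C@@H](C)C=CC1)C(=O)O | intermediate
12 | tert-butyl (1S,2S,4R,5R,8R)-4-iodo-2,8-dimethyl-7-oxo-6-oxabicyclo[3.2.1]octane-2-carboxylate | CC(C)(C)OC(=O)[C@]1(C)[C@H]([C@@H](C)[C@@H](O2)[C@H](I)C1)C2=O | intermediate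
13 | tert-butyl (1S,2S,5S,8R)-2,8-dimethyl-7-oxo-6-oxabicyclo[3.2.1]oct-3-ene-2-carboxylate | CC(C)(C)OC(=O)[C@]1(C)[C@H]([C@@H](C)[C@@H](O2)C=C1)C2=O | intermediate
14 | (1S,2S,5S,8R)-2,8-dimethyl-7-oxo-6-oxabicyclo[3.2.1]oct-3-ene-2-carboxylic acid | OC(=O)[C@]1(C)[C@H]([C@@H](C)[C@@H](O2)C=C1)C2=O | intermediate
15 | ethynyltrimethylsilane | C#C[Si](C)(C)C | starting material
16 | (tert-butyldimethylsilyloxy)acetaldehyde | O=CCO[Si](C)(C)C(C)(C)C | starting material
17 | lithium (trimethylsilyl)acetylide | [Li]C#C[Si](C)(C)C | intermediate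
18 | 1-(tert-butyldimethylsilyloxy)-4-(trimethylsilyl)but-3-yn-2-ol (racemic) | C[Si](C)(C)C#CC(O)CO[Si](C)(C)C(C)(C)C | intermediate
19 | 1-(tert-butyldimethylsilyloxy)-4-(trimethylsilyl)but-3-yn-2-one | C[Si](C)(C)C#CC(=O)CO[Si](C)(C)C(C)(C)C | intermediate
20 | (chloromethyl)triphenylphosphonium chloride | ClC[P+](c1ccccc1)(c1ccccc1)c1ccccc1.[Cl-] | starting material
21 | (chloromethylidene)triphenyl-λ5-phosphane | ClC=P(c1ccccc1)(c1ccccc1)c1ccccc1 | intermediate
22 | (E)-tert-butyl{[2-(chloromethylidene)-4-(trimethylsilyl)but-3-yn-1-yl]oxy}dimethylsilane | Cl/C=C(\C#C[Si](C)(C)C)CO[Si](C)(C)C(C)(C)C | intermediate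
23 | (E)-tert-butyl{[2-(chloromethylidene)but-3-yn-1-yl]oxy}dimethylsilane | Cl/C=C(\C#C)CO[Si](C)(C)C(C)(C)C | intermediate
24 | acid chloride of 14 | ClC(=O)[C@]1(C)[C@H]([C@@H](C)[C@@H](O2)C=C1)C2=O | intermediate
25 | C2 ynone carrying the (E)-chloroenyne arm on the lactone core | Cl/C=C(CO[Si](C)(C)C(C)(C)C)\C#CC(=O)[C@]1(C)[C@H]([C@@H](C)[C@@H](O2)C=C1)C2=O | intermediate
26 | (2S)-propargylic alcohol | Cl/C=C(CO[Si](C)(C)C(C)(C)C)\C#C[C@@H](O)[C@]1(C)[C@H]([C@@H](C)[C@@H](O2)C=C1)C2=O | intermediate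
27 | C2 tert-butyldimethylsilyl ether of 26 | Cl/C=C(CO[Si](C)(C)C(C)(C)C)\C#C[C@@H](O[Si](C)(C)C(C)(C)C)[C@]1(C)[C@H]([C@@H](C)[C@@H](O2)C=C1)C2=O | intermediate
28 | (3Z,5E)-chlorodiene lactone | Cl/C=C(CO[Si](C)(C)C(C)(C)C)\C=C/[C@@H](O[Si](C)(C)C(C)(C)C)[C@]1(C)[C@H]([C@@H](C)[C@@H](O2)C=C1)C2=O | intermediate
29 | bridged C9 lactol (anomers) | Cl/C=C(CO[Si](C)(C)C(C)(C)C)\C=C/[C@@H](O[Si](C)(C)C(C)(C)C)[C@]1(C)[C@H]([C@@H](C)[C@@H](O2)C=C1)C2O | intermediate
30 | dimethyl (S)-malate | COC(=O)C[C@H](O)C(=O)OC | starting material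
31 | dilithium alkoxide enolate of 30 | COC(=O)[C@@H](O[Li])C=C(OC)O[Li] | intermediate
32 | dimethyl (2S,3R)-2-hydroxy-3-methylbutanedioate | COC(=O)[C@@H](O)[C@@H](C)C(=O)OC | intermediate
33 | (2S,3R)-2-hydroxy-3-methylbutanedioic acid | OC(=O)[C@@H](O)[C@@H](C)C(=O)O | intermediate
34 | (2R)-2-[(2S,4S)-2-tert-butyl-5-oxo-1,3-dioxolan-4-yl]propanoic acid | CC(C)(C)[C@H]1O[C@@H]([C@@H](C)C(=O)O)C(=O)O1 | intermediate
35 | tert-butyl (2R)-2-[(2S,4S)-2-tert-butyl-5-oxo-1,3-dioxolan-4-yl]propanoate | CC(C)(C)[C@H]1O[C@@H]([C@@H](C)C(=O)OC(C)(C)C)C(=O)O1 | intermediate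
36 | lithium enolate of 35 | CC(C)(C)[C@H]1OC(=C(O[Li])O1)[C@@H](C)C(=O)OC(C)(C)C | intermediate
37 | aldol adduct (C8–C9 bond, 9-OH and 12-OH free, dioxolanone intact) | Cl/C=C(CO[Si](C)(C)C(C)(C)C)\C=C/[C@@H](O[Si](C)(C)C(C)(C)C)[C@]1(C)[C@H]([C@@H](C)[C@@H](O)C=C1)[C@@H](O)[C@]1(O[C@H](C(C)(C)C)OC1=O)[C@@H](C)C(=O)OC(C)(C)C | intermediate
38 | dioxolanyl lactol (C7 hemiacetal, anomers) | Cl/C=C(CO[Si](C)(C)C(C)(C)C)\C=C/[C@@H](O[Si](C)(C)C(C)(C)C)[C@]1(C)[C@H]([C@@H](C)[C@@H](O)C=C1)[C@@H](O)[C@]1(O[C@H](C(C)(C)C)OC1O)[C@@H](C)C(=O)OC(C)(C)C | intermediate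
39 | C7 α-hydroxy aldehyde with free 8-, 9- and 12-OH | Cl/C=C(CO[Si](C)(C)C(C)(C)C)\C=C/[C@@H](O[Si](C)(C)C(C)(C)C)[C@]1(C)[C@H]([C@@H](C)[C@@H](O)C=C1)[C@@H](O)[C@](C=O)(O)[C@@H](C)C(=O)OC(C)(C)C | intermediate
40 | 9,12-diacetate of 39 | Cl/C=C(CO[Si](C)(C)C(C)(C)C)\C=C/[C@@H](O[Si](C)(C)C(C)(C)C)[C@]1(C)[C@H]([C@@H](C)[C@@H](OC(C)=O)C=C1)[C@@H](OC(C)=O)[C@](C=O)(O)[C@@H](C)C(=O)OC(C)(C)C | intermediate
41 | C16 allylic alcohol | Cl/C=C(CO)\C=C/[C@@H](O[Si](C)(C)C(C)(C)C)[C@]1(C)[C@H]([C@@H](C)[C@@H](OC(C)=O)C=C1)[C@@H](OC(C)=O)[C@](C=O)(O)[C@@H](C)C(=O)OC(C)(C)C | intermediate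
42 | C16 allylic mesylate | Cl/C=C(COS(C)(=O)=O)\C=C/[C@@H](O[Si](C)(C)C(C)(C)C)[C@]1(C)[C@H]([C@@H](C)[C@@H](OC(C)=O)C=C1)[C@@H](OC(C)=O)[C@](C=O)(O)[C@@H](C)C(=O)OC(C)(C)C | intermediate
43 | C16 allylic bromide | Cl/C=C(CBr)\C=C/[C@@H](O[Si](C)(C)C(C)(C)C)[C@]1(C)[C@H]([C@@H](C)[C@@H](OC(C)=O)C=C1)[C@@H](OC(C)=O)[C@](C=O)(O)[C@@H](C)C(=O)OC(C)(C)C | intermediate
44 | C8 triethylsilyl ether of 43 | Cl/C=C(CBr)\C=C/[C@@H](O[Si](C)(C)C(C)(C)C)[C@]1(C)[C@H]([C@@H](C)[C@@H](OC(C)=O)C=C1)[C@@H](OC(C)=O)[C@](C=O)(O[Si](CC)(CC)CC)[C@@H](C)C(=O)OC(C)(C)C | intermediate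
45 | γ-chloroallylchromium dichloride derived from 44 | Cl/C=C(C[Cr](Cl)Cl)\C=C/[C@@H](O[Si](C)(C)C(C)(C)C)[C@]1(C)[C@H]([C@@H](C)[C@@H](OC(C)=O)C=C1)[C@@H](OC(C)=O)[C@](C=O)(O[Si](CC)(CC)CC)[C@@H](C)C(=O)OC(C)(C)C | intermediate
46 | ten-membered carbocycle, anti 6-chloro-7-hydroxy, C5=C16 exocyclic | C=C1/C=C\[C@@H](O[Si](C)(C)C(C)(C)C)[C@]2(C)[C@H]([C@@H](C)[C@@H](OC(C)=O)C=C2)[C@@H](OC(C)=O)[C@](O[Si](CC)(CC)CC)([C@@H](C)C(=O)OC(C)(C)C)[C@@H](O)[C@H]1Cl | intermediate
47 | γ-lactone with free 8-OH and C2 silyl ether | C=C1/C=C\[C@@H](O[Si](C)(C)C(C)(C)C)[C@]2(C)[C@H]([C@@H](C)[C@@H](OC(C)=O)C=C2)[C@@H](OC(C)=O)[C@]3(O)[C@@H](C)C(=O)O[C@H]3[C@H]1Cl | intermediate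
48 | triene with free C2 hydroxyl (precursor of the key step) | C=C1/C=C\[C@@H](O)[C@]2(C)[C@H]([C@@H](C)[C@@H](OC(C)=O)C=C2)[C@@H](OC(C)=O)[C@]3(O)[C@@H](C)C(=O)O[C@H]3[C@H]1Cl | intermediate
49 | C3–C4 mono-oxirane (oxirane cis to O2) | C=C1[C@H]2O[C@H]2[C@@H](O)[C@]2(C)[C@H]([C@@H](C)[C@@H](OC(C)=O)C=C2)[C@@H](OC(C)=O)[C@]2(O)[C@@H](C)C(=O)O[C@H]2[C@H]1Cl | intermediate
50 | bis-oxirane, 2-deacetyl target (product of the key step) | C=C1[C@H]2O[C@H]2[C@@H](O)[C@]2(C)[C@H]([C@@H](C)[C@@H](OC(C)=O)[C@@H]3O[C@@H]32)[C@@H](OC(C)=O)[C@]2(O)[C@@H](C)C(=O)O[C@H]2[C@H]1Cl | intermediate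
51 | CNP0229305.1 | C=C1[C@H]2O[C@H]2[C@@H](OC(C)=O)[C@]2(C)[C@H]([C@@H](C)[C@@H](OC(C)=O)[C@@H]3O[C@@H]32)[C@@H](OC(C)=O)[C@]2(O)[C@@H](C)C(=O)O[C@H]2[C@H]1Cl | target

Total step count: 32. Longest linear sequence: 24 (steps 1–8, 13–17, 22–32). The side branches are steps 9–12 and steps 18–21.

Steps most likely to fail

Step 28 (ring closure by chloroallylation).
- What may go wrong: oligomerisation instead of cyclisation, attack on the wrong aldehyde face under the strain of the forming ring, or further reduction of the new allylic chloride by excess divalent chromium.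
- Fallback: only known reaction types are used. The C6–C7 bond is made between separate partners and the ring is closed at C3=C4 by metathesis. The fallback sets out from acid 14 and alkyne 23 and returns at lactone 47.
- The core partner is prepared first. Acid chloride 24 is coupled with tributyl(vinyl)stannane (PdCl2(PPh3)2 cat., Stille acylation) to give vinyl ketone F1. Reduction with (S)-Me-CBS gives allylic alcohol F2, and tBuMe2SiOTf gives silyl ether F3.
- The operations of steps 17, 22, 23, 24 and 27 then give in turn bridged lactol F4, aldol adduct F5, dioxolanyl lactol F6 (which collapses on work-up), hydroxy aldehyde F7, diacetate F8 and triethylsilyl ether F9.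
- The small partner is prepared separately. Alkyne 23 is semihydrogenated (Pd/CaCO3 with Pb(OAc)2) to chlorodiene silyl ether F10. This is desilylated with HF·pyridine to dienol F11 and converted with CBr4 and PPh3 into dienyl bromide F12.
- CrCl2 turns F12 into chloroallylchromium reagent F13. It adds to F9 in the open-chain, intermolecular manner known for 1,3-dichloropropene and gives anti chlorohydrin F14.
- CF3CO2H closes the lactone to give tetraene F15. Ring-closing diene–ene metathesis with the second-generation Hoveyda–Grubbs catalyst at high dilution then joins C3 and C4, where the ring size favours Z, and gives 47.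

Step 31 (double epoxidation).
- What may go wrong: oxygen delivery to the wrong face of C3=C4 if the ring cannot adopt the geometry the vanadate needs, or oxidation of the hindered allylic alcohol to the enone.
- Fallback: the C2 epimer is used, so that a peracid alone makes both oxiranes, and C2 is corrected afterwards. The fallback sets out from 48 and returns at 50.
- Dess–Martin oxidation gives dienone F16, and (R)-Me-CBS with catecholborane gives C2-epimeric alcohol F17.
- In this epimer the 120° geometry of the hydrogen-bonded peracid and the exposed alkene face both lead to the C3/C4 configuration of the target. mCPBA therefore gives first C2-epimeric mono-oxirane F18 and then C2-epimeric bis-oxirane F19.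
- Dess–Martin oxidation gives epoxy ketone F20. Zn(BH4)2, chelated between the ketone and the oxirane oxygen, delivers hydride from the C3–H side and gives the cis (erythro) epoxy alcohol 50.

Step 22 (aldol on the lactol).
- What may go wrong: the lithium lactolate stays closed, so that the enolate decays before it adds, or the adduct undergoes retro-aldol cleavage on warming.
- Fallback: a free, protected aldehyde replaces the lactol. The fallback sets out from lactone 28 and returns at 37.
- Aminolysis with MeONHMe·HCl and iPrMgCl gives hydroxy Weinreb amide F21, and Et3SiOTf gives 12-O-triethylsilyl amide F22.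
- iBu2AlH gives C9 aldehyde F23, and enolate 36 adds at −78 °C to give 12-O-silylated aldol adduct F24.
- Pyridinium tosylate in MeOH at 0 °C removes the secondary triethylsilyl group in preference to the tert-butyldimethylsilyl ethers and gives 37.

Further compounds
F1 | step 28 | vinyl ketone on the lactone core | C=CC(=O)[C@]1(C)[C@H]([C@@H](C)[C@@H](O2)C=C1)C2=O
F2 | step 28 | C2 allylic alcohol (C2 as in the target) | C=C[C@@H](O)[C@]1(C)[C@H]([C@@H](C)[C@@H](O2)C=C1)C2=O
F3 | step 28 | C2 tert-butyldimethylsilyl ether | C=C[C@@H](O[Si](C)(C)C(C)(C)C)[C@]1(C)[C@H]([C@@H](C)[C@@H](O2)C=C1)C2=O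
F4 | step 28 | bridged C9 lactol (anomers) | C=C[C@@H](O[Si](C)(C)C(C)(C)C)[C@]1(C)[C@H]([C@@H](C)[C@@H](O2)C=C1)C2O
F5 | step 28 | aldol adduct of the vinyl series | C=C[C@@H](O[Si](C)(C)C(C)(C)C)[C@]1(C)[C@H]([C@@H](C)[C@@H](O)C=C1)[C@@H](O)[C@]1(O[C@H](C(C)(C)C)OC1=O)[C@@H](C)C(=O)OC(C)(C)C
F6 | step 28 | dioxolanyl lactol of the vinyl series (anomers) | C=C[C@@H](O[Si](C)(C)C(C)(C)C)[C@]1(C)[C@H]([C@@H](C)[C@@H](O)C=C1)[C@@H](O)[C@]1(O[C@H](C(C)(C)C)OC1O)[C@@H](C)C(=O)OC(C)(C)C
F7 | step 28 | C7 α-hydroxy aldehyde of the vinyl series | C=C[C@@H](O[Si](C)(C)C(C)(C)C)[C@]1(C)[C@H]([C@@H](C)[C@@H](O)C=C1)[C@@H](O)[C@](C=O)(O)[C@@H](C)C(=O)OC(C)(C)C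
F8 | step 28 | 9,12-diacetate of the vinyl series | C=C[C@@H](O[Si](C)(C)C(C)(C)C)[C@]1(C)[C@H]([C@@H](C)[C@@H](OC(C)=O)C=C1)[C@@H](OC(C)=O)[C@](C=O)(O)[C@@H](C)C(=O)OC(C)(C)C
F9 | step 28 | C8 triethylsilyl ether of the vinyl series | C=C[C@@H](O[Si](C)(C)C(C)(C)C)[C@]1(C)[C@H]([C@@H](C)[C@@H](OC(C)=O)C=C1)[C@@H](OC(C)=O)[C@](C=O)(O[Si](CC)(CC)CC)[C@@H](C)C(=O)OC(C)(C)C
F10 | step 28 | (E)-tert-butyl{[2-(chloromethylidene)but-3-en-1-yl]oxy}dimethylsilane | Cl/C=C(\C=C)CO[Si](C)(C)C(C)(C)C
F11 | step 28 | (E)-2-(chloromethylidene)but-3-en-1-ol | Cl/C=C(\C=C)CO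
F12 | step 28 | 2-(bromomethyl)-1-chlorobuta-1,3-diene (Cl cis to vinyl) | Cl/C=C(\C=C)CBr
F13 | step 28 | chloroallylchromium dichloride from F12 | Cl/C=C(\C=C)C[Cr](Cl)Cl
F14 | step 28 | open-chain anti 6-chloro-7-hydroxy adduct | C=C[C@@H](O[Si](C)(C)C(C)(C)C)[C@]1(C)[C@H]([C@@H](C)[C@@H](OC(C)=O)C=C1)[C@@H](OC(C)=O)[C@](O[Si](CC)(CC)CC)([C@@H](C)C(=O)OC(C)(C)C)[C@@H](O)[C@@H](Cl)C(=C)C=C
F15 | step 28 | γ-lactone tetraene, metathesis substrate | C=C[C@@H](O[Si](C)(C)C(C)(C)C)[C@]1(C)[C@H]([C@@H](C)[C@@H](OC(C)=O)C=C1)[C@@H](OC(C)=O)[C@]1(O)[C@@H](C)C(=O)O[C@H]1[C@@H](Cl)C(=C)C=C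
F16 | step 31 | C2 dienone | C=C1/C=C\C(=O)[C@]2(C)[C@H]([C@@H](C)[C@@H](OC(C)=O)C=C2)[C@@H](OC(C)=O)[C@]3(O)[C@@H](C)C(=O)O[C@H]3[C@H]1Cl
F17 | step 31 | C2 epimer of 48 | C=C1/C=C\[C@H](O)[C@]2(C)[C@H]([C@@H](C)[C@@H](OC(C)=O)C=C2)[C@@H](OC(C)=O)[C@]3(O)[C@@H](C)C(=O)O[C@H]3[C@H]1Cl
F18 | step 31 | C2 epimer of 49 | C=C1[C@H]2O[C@H]2[C@H](O)[C@]2(C)[C@H]([C@@H](C)[C@@H](OC(C)=O)C=C2)[C@@H](OC(C)=O)[C@]2(O)[C@@H](C)C(=O)O[C@H]2[C@H]1Cl
F19 | step 31 | C2 epimer of 50 | C=C1[C@H]2O[C@H]2[C@H](O)[C@]2(C)[C@H]([C@@H](C)[C@@H](OC(C)=O)[C@@H]3O[C@@H]32)[C@@H](OC(C)=O)[C@]2(O)[C@@H](C)C(=O)O[C@H]2[C@H]1Cl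
F20 | step 31 | C2 epoxy ketone (bis-oxirane) | C=C1[C@H]2O[C@H]2C(=O)[C@]2(C)[C@H]([C@@H](C)[C@@H](OC(C)=O)[C@@H]3O[C@@H]32)[C@@H](OC(C)=O)[C@]2(O)[C@@H](C)C(=O)O[C@H]2[C@H]1Cl
F21 | step 22 | C9 Weinreb amide with free 12-OH | Cl/C=C(CO[Si](C)(C)C(C)(C)C)\C=C/[C@@H](O[Si](C)(C)C(C)(C)C)[C@]1(C)[C@H]([C@@H](C)[C@@H](O)C=C1)C(=O)N(C)OC
F22 | step 22 | 12-O-triethylsilyl Weinreb amide | Cl/C=C(CO[Si](C)(C)C(C)(C)C)\C=C/[C@@H](O[Si](C)(C)C(C)(C)C)[C@]1(C)[C@H]([C@@H](C)[C@@H](O[Si](CC)(CC)CC)C=C1)C(=O)N(C)OC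
F23 | step 22 | C9 aldehyde with 12-O-triethylsilyl group | Cl/C=C(CO[Si](C)(C)C(C)(C)C)\C=C/[C@@H](O[Si](C)(C)C(C)(C)C)[C@]1(C)[C@H]([C@@H](C)[C@@H](O[Si](CC)(CC)CC)C=C1)C=O
F24 | step 22 | 12-O-triethylsilyl aldol adduct | Cl/C=C(CO[Si](C)(C)C(C)(C)C)\C=C/[C@@H](O[Si](C)(C)C(C)(C)C)[C@]1(C)[C@H]([C@@H](C)[C@@H](O[Si](CC)(CC)CC)C=C1)[C@@H](O)[C@]1(O[C@H](C(C)(C)C)OC1=O)[C@@H](C)C(=O)OC(C)(C)C
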